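**Retrosynthetic overview**
1. Target ⇐ hydrogenolysis of its penta-O-benzyl ether.
2. Both pyranone rings (the two O1–C2 bonds and all four stereocentres) ⇐ one catalytic enantioselective double oxa-Michael cyclisation of an α,α'-linked bis(2'-hydroxychalcone); the 5,7-dioxygenated chromanone ring is expected to close first, the 7-oxygenated one second.
3. Bis-chalcone ⇐ double Claisen–Schmidt condensation of an unsymmetrical 1,4-diarylbutane-1,4-dione with 4-(benzyloxy)benzaldehyde.
4. 1,4-Diketone (future C3–C3'' bond) ⇐ alkylation of the dianion of 2-hydroxy-4,6-bis(benzyloxy)acetophenone with the α-bromo ketone from 4-benzyloxy-2-hydroxyacetophenone (phenol masked as a TBS ether that falls off during the condensation).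
5. All aromatic rings are bought; no ring is made before the key step.

Assumption: the target is taken exactly as the given SMILES, which I read as the 2,3-trans/2'',3''-trans (2S,3R,2''S,3''R) 3,3''-biflavanone.

**Step 1**
Reactants: 1 phloroacetophenone [1-(2,4,6-trihydroxyphenyl)ethanone]
Product: 2 1-[2,4-bis(benzyloxy)-6-hydroxyphenyl]ethanone
Conditions: BnBr (2.05 equiv), K2CO3 (2.2 equiv), DMF, 0 °C → rt
Reagents that add atoms: benzyl bromide, BrCc1ccccc1
Why: Williamson etherification under weak base alkylates the 4-OH and one ortho OH, while the last ortho OH is locked in the hydrogen bond to the acetyl group and stays free; no stereocentre is formed.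

**Step 2**
Reactants: 3 1-[4-(benzyloxy)-2-hydroxyphenyl]ethanone
Product: 4 1-[4-(benzyloxy)-2-(tert-butyldimethylsilyloxy)phenyl]ethanone
Conditions: TBSCl (1.3 equiv), imidazole (2.5 equiv), DMF, 40 °C
Reagents that add atoms: tert-butyldimethylsilyl chloride (TBSCl), CC(C)(C)[Si](C)(C)Cl
Why: Imidazole-promoted silylation masks the phenol so the derived α-bromo ketone cannot close to a benzofuran-3-one, and an aryl silyl ether is chosen because the KOH of step 5 removes it without a separate step; no stereocentre.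

**Step 3**
Reactants: 4 1-[4-(benzyloxy)-2-(tert-butyldimethylsilyloxy)phenyl]ethanone
Product: 6 2-bromo-1-[4-(benzyloxy)-2-(tert-butyldimethylsilyloxy)phenyl]ethanone, via trimethylsilyl enol ether 5 (not isolated)
Conditions: LiN(SiMe3)2 (1.1 equiv), TMSCl (1.2 equiv, internal quench), THF, −78 °C; then NBS (1.05 equiv), −78 → 0 °C
Reagents that add atoms: N-bromosuccinimide (NBS), O=C1CCC(=O)N1Br; chlorotrimethylsilane (TMSCl), C[Si](C)(C)Cl (its atoms stay in 5 only)
Why: Kinetic enolisation with immediate silyl trapping gives the enol silane, which NBS brominates at carbon much faster than the alkoxyarene ring (electrophilic α-bromination of a silyl enol ether) under acid-free conditions that spare the TBS and benzyl ethers; no stereocentre.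

**Step 4**
Reactants: 2 1-[2,4-bis(benzyloxy)-6-hydroxyphenyl]ethanone; 6 2-bromo-1-[4-(benzyloxy)-2-(tert-butyldimethylsilyloxy)phenyl]ethanone
Product: 8 1-[4-(benzyloxy)-2-(tert-butyldimethylsilyloxy)phenyl]-4-[2,4-bis(benzyloxy)-6-hydroxyphenyl]butane-1,4-dione, via dilithium phenoxide-enolate 7 (not isolated)
Conditions: 2 (1.2 equiv), LiN(SiMe3)2 (2.4 equiv), THF, −78 → −30 °C; then 6 (1.0 equiv), −78 → 0 °C; AcOH quench
Reagents that add atoms: lithium bis(trimethylsilyl)amide, [Li+].C[Si](C)(C)[N-][Si](C)(C)C (lithium stays in 7 only)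
Why: The dianion of an ortho-hydroxyacetophenone reacts at the enolate carbon, not at the chelated phenoxide, and displaces bromide from the α-bromo ketone (SN2 enolate alkylation), whose carbonyl is shielded by the ortho-OTBS group and deactivated by two oxygen donors; any TBS lost here is harmless because step 5 removes it; no stereocentre.

**Step 5**
Reactants: 8 1-[4-(benzyloxy)-2-(tert-butyldimethylsilyloxy)phenyl]-4-[2,4-bis(benzyloxy)-6-hydroxyphenyl]butane-1,4-dione; 9 4-(benzyloxy)benzaldehyde (2.6 equiv)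
Product: 11 (2E,3E)-1-[4-(benzyloxy)-2-hydroxyphenyl]-4-[2,4-bis(benzyloxy)-6-hydroxyphenyl]-2,3-bis[4-(benzyloxy)benzylidene]butane-1,4-dione, via desilylated diketone 10 (not isolated)
Conditions: KOH (50% aq, 10 equiv), EtOH–THF, 0 °C → rt, 36 h, dark; cold 1 M HCl to pH 5–6
Reagents that add atoms: none
Why: Hydroxide first cleaves the aryl TBS ether, then a double Claisen–Schmidt condensation (aldol addition, E1cB dehydration) at both α-methylenes gives the E,E-bis(arylidene) diketone, which stays open as its bis-phenoxide in strong base; no stereocentre, both alkenes E (aryl trans to C=O).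

**Step 6**
Reactants: 11 (2E,3E)-1-[4-(benzyloxy)-2-hydroxyphenyl]-4-[2,4-bis(benzyloxy)-6-hydroxyphenyl]-2,3-bis[4-(benzyloxy)benzylidene]butane-1,4-dione
Product: 13 (2S,3R,2''S,3''R)-7,4',5'',7'',4'''-pentakis(benzyloxy)-3,3''-biflavanone, via monocyclised vinylflavanone 12 (not isolated)
Conditions: 3-{[3,5-bis(trifluoromethyl)phenyl]amino}-4-{[(9R)-6'-methoxycinchonan-9-yl]amino}cyclobut-3-ene-1,2-dione (quinidine-derived squaramide, 10 mol%), 4 Å MS, toluene, −20 °C → rt, 72 h, dark
Reagents that add atoms: none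
Why: Proposed new method: a double enantioselective 6-endo-trig oxa-Michael cyclisation of an α,α'-linked bis(2'-hydroxychalcone), a substrate class not yet cyclised asymmetrically; the squaramide NH pair binds the enone carbonyl while the quinuclidine deprotonates the chelated 2'-OH, so the phenol adds to one face of the E-enone (setting C2) and the quinuclidinium returns the proton to C3 from the same face (syn O/H addition across an E-alkene gives 2,3-trans, which is also the diequatorial thermodynamic arrangement of the enolisable C3/C3'' centres); the 5,7-dioxygenated half closes first under catalyst control (12), the second closure is expected to be a matched catalyst-plus-substrate case, and the minor mismatched pathway ends in a separable meso-type diastereomer, which raises the ee of 13 (Horeau-type amplification); having no free para-phenol and no strong base limits retro-oxa-Michael racemisation; closest known reaction type: cinchona thiourea or squaramide catalysed intramolecular oxa-Michael addition of phenols to enones and to alkylidene β-keto esters giving chromans and flavanones.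

**Step 7**
Reactants: 13 (2S,3R,2''S,3''R)-7,4',5'',7'',4'''-pentakis(benzyloxy)-3,3''-biflavanone
Product: 14 (2S,3R)-3-[(2S,3R)-5,7-dihydroxy-2-(4-hydroxyphenyl)-4-oxochroman-3-yl]-7-hydroxy-2-(4-hydroxyphenyl)chroman-4-one (target CNP0138443.1)
Conditions: H2 (1 atm), Pd/C (10 wt%), EtOAc–MeOH 1:1, rt, stopped at full conversion
Reagents that add atoms: none
Why: Heterogeneous hydrogenolysis of the five aryl benzyl ethers is neutral, so it neither enolises C3/C3'' nor opens the pyranone rings (the hindered cyclic C2–O bonds cleave far more slowly than ArO–CH2Ph), and the four stereocentres are carried through unchanged.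

**Compound list**
1 | phloroacetophenone, 1-(2,4,6-trihydroxyphenyl)ethanone | CC(=O)c1c(O)cc(O)cc1O | starting material
2 | 1-[2,4-bis(benzyloxy)-6-hydroxyphenyl]ethanone | CC(=O)c1c(O)cc(OCc2ccccc2)cc1OCc1ccccc1 | intermediate
3 | 1-[4-(benzyloxy)-2-hydroxyphenyl]ethanone | CC(=O)c1ccc(OCc2ccccc2)cc1O | starting material
4 | 1-[4-(benzyloxy)-2-(tert-butyldimethylsilyloxy)phenyl]ethanone | CC(=O)c1ccc(OCc2ccccc2)cc1O[Si](C)(C)C(C)(C)C | intermediate
5 | trimethylsilyl enol ether of 4, {1-[4-(benzyloxy)-2-(tert-butyldimethylsilyloxy)phenyl]ethenyloxy}trimethylsilane | C=C(O[Si](C)(C)C)c1ccc(OCc2ccccc2)cc1O[Si](C)(C)C(C)(C)C | intermediate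
6 | 2-bromo-1-[4-(benzyloxy)-2-(tert-butyldimethylsilyloxy)phenyl]ethanone | O=C(CBr)c1ccc(OCc2ccccc2)cc1O[Si](C)(C)C(C)(C)C | intermediate
7 | dilithium phenoxide-enolate of 2 | [Li+].[Li+].C=C([O-])c1c([O-])cc(OCc2ccccc2)cc1OCc1ccccc1 | intermediate
8 | 1-[4-(benzyloxy)-2-(tert-butyldimethylsilyloxy)phenyl]-4-[2,4-bis(benzyloxy)-6-hydroxyphenyl]butane-1,4-dione | O=C(CCC(=O)c1c(O)cc(OCc2ccccc2)cc1OCc1ccccc1)c1ccc(OCc2ccccc2)cc1O[Si](C)(C)C(C)(C)C | intermediate
9 | 4-(benzyloxy)benzaldehyde | O=Cc1ccc(OCc2ccccc2)cc1 | starting material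
10 | 1-[4-(benzyloxy)-2-hydroxyphenyl]-4-[2,4-bis(benzyloxy)-6-hydroxyphenyl]butane-1,4-dione | O=C(CCC(=O)c1c(O)cc(OCc2ccccc2)cc1OCc1ccccc1)c1ccc(OCc2ccccc2)cc1O | intermediate
11 | (2E,3E)-1-[4-(benzyloxy)-2-hydroxyphenyl]-4-[2,4-bis(benzyloxy)-6-hydroxyphenyl]-2,3-bis[4-(benzyloxy)benzylidene]butane-1,4-dione | O=C(c1ccc(OCc2ccccc2)cc1O)/C(=C/c1ccc(OCc2ccccc2)cc1)C(=C/c1ccc(OCc2ccccc2)cc1)\C(=O)c1c(O)cc(OCc2ccccc2)cc1OCc1ccccc1 | intermediate
12 | (2S,3R)-5,7-bis(benzyloxy)-2-[4-(benzyloxy)phenyl]-3-{(E)-1-[4-(benzyloxy)-2-hydroxybenzoyl]-2-[4-(benzyloxy)phenyl]ethenyl}chroman-4-one | O=C(c1ccc(OCc2ccccc2)cc1O)/C(=C/c1ccc(OCc2ccccc2)cc1)[C@H]1C(=O)c2c(OCc3ccccc3)cc(OCc3ccccc3)cc2O[C@@H]1c1ccc(OCc2ccccc2)cc1 | intermediate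
13 | (2S,3R,2''S,3''R)-7,4',5'',7'',4'''-pentakis(benzyloxy)-3,3''-biflavanone, i.e. (2S,3R)-7-(benzyloxy)-3-{(2S,3R)-5,7-bis(benzyloxy)-2-[4-(benzyloxy)phenyl]-4-oxochroman-3-yl}-2-[4-(benzyloxy)phenyl]chroman-4-one | O=C1c2ccc(OCc3ccccc3)cc2O[C@H](c2ccc(OCc3ccccc3)cc2)[C@H]1[C@H]1C(=O)c2c(OCc3ccccc3)cc(OCc3ccccc3)cc2O[C@@H]1c1ccc(OCc2ccccc2)cc1 | intermediate
14 | (2S,3R)-3-[(2S,3R)-5,7-dihydroxy-2-(4-hydroxyphenyl)-4-oxochroman-3-yl]-7-hydroxy-2-(4-hydroxyphenyl)chroman-4-one | O=C1c2ccc(O)cc2O[C@H](c2ccc(O)cc2)[C@H]1[C@H]1C(=O)c2c(O)cc(O)cc2O[C@@H]1c1ccc(O)cc1 | target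

**Totals and risks**
Total step count: 7. Longest linear sequence: 6 (3 → 4 → 6 → 8 → 11 → 13 → 14).

The three steps most likely to fail:

Step 6 (proposed double oxa-Michael cyclisation). The α-branched enones may react slowly under mild bifunctional catalysis, and catalyst control in the second closure may be incomplete. The (2S) sense of this catalyst pseudo-enantiomer is an assumption by analogy and must be checked on the mono-chalcone made from 3 and 9; the quinine-derived catalyst gives the opposite sense. The fallback uses known chemistry and sets out from 11: classical thermodynamic chalcone-to-flavanone cyclisation (NaOAc, EtOH, reflux) gives the racemic trans,trans product, that is 13 together with the mirror-image (2R,3S,2''R,3''S)-pentabenzyl biflavanone F1. After silica chromatography the two enantiomers are separated by preparative chiral SFC on an amylose tris(3,5-dimethylphenylcarbamate) phase, and the route is rejoined at 13.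

Step 5 (double Claisen–Schmidt condensation). After the first condensation the enone can isomerise under base to an ene-dione, or the reaction can stop at the mono-arylidene stage. The fallback sets out from 8 and separates addition from elimination. Boron-mediated double aldol addition (n-Bu2BOTf, iPr2NEt, CH2Cl2, −78 °C, then 9, buffered H2O2 work-up) gives the bis-aldol adduct F2 as a diastereomer mixture. Acetylation (Ac2O, Et3N, DMAP) gives the triacetate F3. DBU in CH2Cl2 at 0 °C eliminates both β-acetoxy groups to the acetylated silylated bis-enone F4. Brief KOH in aqueous EtOH at 0 °C removes the aryl acetate and the TBS group, and the route is rejoined at 11.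

Step 4 (dianion alkylation). Carbonyl addition to the bromo ketone, proton transfer or bromine transfer could compete with SN2 displacement. The fallback sets out from 2 and switches to a radical coupling. TMSOTf and Et3N in CH2Cl2 at 0 °C convert 2 into its bis(trimethylsilyl) derivative F5 (silyl enol ether plus aryl silyl ether). Visible-light photoredox coupling of F5 with 6 (Ir(ppy)3, 1 mol%, blue LEDs, MeCN, rt; α-keto radical addition to the enol silane) followed by a dilute citric acid work-up removes the trimethylsilyl groups, and the route is rejoined at 8.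

**Further compounds**
F1 | step 6 | (2R,3S,2''R,3''S)-7,4',5'',7'',4'''-pentakis(benzyloxy)-3,3''-biflavanone (mirror image of 13) | O=C1c2ccc(OCc3ccccc3)cc2O[C@@H](c2ccc(OCc3ccccc3)cc2)[C@@H]1[C@@H]1C(=O)c2c(OCc3ccccc3)cc(OCc3ccccc3)cc2O[C@H]1c1ccc(OCc2ccccc2)cc1
F2 | step 5 | 1-[4-(benzyloxy)-2-(tert-butyldimethylsilyloxy)phenyl]-4-[2,4-bis(benzyloxy)-6-hydroxyphenyl]-2,3-bis{[4-(benzyloxy)phenyl](hydroxy)methyl}butane-1,4-dione (diastereomer mixture) | CC(C)(C)[Si](C)(C)Oc1cc(OCc2ccccc2)ccc1C(=O)C(C(O)c1ccc(OCc2ccccc2)cc1)C(C(O)c1ccc(OCc2ccccc2)cc1)C(=O)c1c(O)cc(OCc2ccccc2)cc1OCc1ccccc1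
F3 | step 5 | triacetate of F2 (two carbinol acetates and the aryl acetate) | CC(C)(C)[Si](C)(C)Oc1cc(OCc2ccccc2)ccc1C(=O)C(C(OC(C)=O)c1ccc(OCc2ccccc2)cc1)C(C(OC(C)=O)c1ccc(OCc2ccccc2)cc1)C(=O)c1c(OC(C)=O)cc(OCc2ccccc2)cc1OCc1ccccc1
F4 | step 5 | (2E,3E)-1-[4-(benzyloxy)-2-(tert-butyldimethylsilyloxy)phenyl]-4-[2-acetoxy-4,6-bis(benzyloxy)phenyl]-2,3-bis[4-(benzyloxy)benzylidene]butane-1,4-dione | CC(C)(C)[Si](C)(C)Oc1cc(OCc2ccccc2)ccc1C(=O)/C(=C/c1ccc(OCc2ccccc2)cc1)C(=C/c1ccc(OCc2ccccc2)cc1)\C(=O)c1c(OC(C)=O)cc(OCc2ccccc2)cc1OCc1ccccc1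
F5 | step 4 | bis(trimethylsilyl) derivative of 2, {1-[2,4-bis(benzyloxy)-6-(trimethylsilyloxy)phenyl]ethenyloxy}trimethylsilane | C=C(O[Si](C)(C)C)c1c(O[Si](C)(C)C)cc(OCc2ccccc2)cc1OCc1ccccc1
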